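(Its constants were chosen freely; no experiment stands behind them.)

Beta cannot carry its electrophile wholly to product if each turn costs more nucleophile than the 1.19 it holds per electrophile.

in all of them: electrophile 0.84 M; protic impurity 0.840 M; time 4.0 d
- beta: nucleophile 1.00 M
- epsilon: nucleophile 1.50 M
- alpha: nucleophile 2.30 M

    nucleophile + protic impurity → quenched reagent (k1 = 6.3 × 10⁻⁴ /M/min)
    electrophile ⇌ dormant form (K2 = 0.25, k2 = 2.1 × 10⁻⁴ /min)
    electrophile + nucleophile → acid set free + product (k3 = 0.0027 /M/min)
    nucleophile + acid set free ⇌ protonated nucleophile, settled at all times (K4 = 3000 /M)
    nucleophile + product ⇌ idle adduct, settled at all times (K5 = 1.4 /M)

- part of the electrophile that has reacted at the end, beta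
- part of the electrophile that has reacted at the end, epsilon
- part of the electrophile that has reacted at the end, alpha
- what raising the concentration of nucleophile from its lowest to its highest value here does to the part of the electrophile that has reacted (changes below 5 percentage points count as none) (no change / it rises / it falls)

- what is said of product includes idle adduct
- what has gone from electrophile into another species counts as reacted, even if it can come back
- run time (beta): 4.0 d

So I write the balance of the nucleophile. One nucleophile enters the main step, and while free nucleophile stands a second follows the acid set free, because the constant of that binding times the charged nucleophile in beta is 3000, far above one. The protic impurity takes more: at the start of beta the main step uses nucleophile 4.3 times as fast as the quench. Holding that starting ratio, I get the price, the nucleophile lost per electrophile turned 2.23. Beta, epsilon and alpha share it, since their electrophile and impurity charges are equal.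

Nucleophile charge over price times electrophile charge gives my estimate of the reach, the product as a fraction of the electrophile charged: 0.533 in beta, 0.800 in epsilon, 1.23 in alpha. Below one, nucleophile is the limiting reagent. For the reacted part to stay unchanged on this reckoning, the reach of beta would already have to be one, and it stands at 0.533, so I expect a rise.

In beta the relaxation half-life of the dormant form, 0.458 d, is short against 4.0 d, so 0.200 of the unturned electrophile counts as reacted. That gives 62.6 % for beta and 84.0 % for epsilon, and with a reach above one in alpha I put down 100 % there.

The forecast says 63 %, 80 % and 96 %, with the answer on the trend "it rises", on the ground that “Each electrophile consumed costs two nucleophiles”; my figures for epsilon and alpha lie above its values.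

The flask gives 62.4 % in beta, 80.0 % in epsilon and 97.2 % in alpha, and the answer on the trend is "it rises", by 35 percentage points. For the neighbour of beta with 2.1 M of electrophile, other charges and time unchanged, the extra part of my price 2.23 shrinks with the electrophile charge, so I reckon a price of 2.09, a reach of 0.227 and a reacted part of 38.2 %. That flask holds 24.8 % of its charged electrophile as product and nucleophile at 0.138 % of its charge after 4.00 d, with 39.9 % of its electrophile reacted.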